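The route disconnects the O–C10 bond of the furanone ring. The oxygen bridge between C3 and C10 of the ten-membered carbocycle, with oxygen also on C1, is traced back to a 3-oxo germacranolide whose C1=C10 alkene is epoxidised. In one acid-mediated operation the C3 carbonyl oxygen opens the (1R,10R)-epoxide at tertiary C10, closing the dihydrofuran ring, setting C10 by inversion and leaving the C1 hydroxyl. The precursor is a 4Z-enone 1(10)-epoxide that already carries the trans-fused α-methylene lactone, the C8 isovalerate and a C15 silyl ether. It is assembled by acyclic stereocontrol from one chiral epoxide and ring-closed by a chromium-mediated alkenyl iodide–aldehyde coupling.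

Key step: step 17

Assumption: germacrane numbering (C1–C15) is used for all intermediates; the two C3 epimers formed in step 14 are carried on together because C3 becomes a carbonyl in step 15.
Design remark: the epoxy ketone 30 is reached only through buffered, base-free steps after ring closure, because a 3-oxo 1(10)-epoxide eliminates with base and cyclises early with acid. The C8 ester and the methylene lactone are already in place, so only oxidation and desilylation follow the key step.

Step 1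
Reactants: 1 pent-3-yn-1-ol
Product: 2 1-methoxy-4-[(pent-3-yn-1-yloxy)methyl]benzene
Conditions: NaH, PMBCl, Bu4NI (cat.), THF/DMF, 0 → 23 °C
Reagents that add atoms: 4-methoxybenzyl chloride, COc1ccc(CCl)cc1
Why: Williamson etherification of the sodium alkoxide with the benzylic chloride gives a PMB ether that tolerates the organometallic and enolate steps ahead and can later be removed oxidatively beside the silyl ether.

Step 2
Reactants: 2 PMB ether of pent-3-yn-1-ol
Product: 4 1-({[(3E)-4-iodopent-3-en-1-yl]oxy}methyl)-4-methoxybenzene, via alkenylzirconocene chloride 3 (not isolated)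
Conditions: Cp2Zr(H)Cl (2.5 equiv), THF, 50 °C; then I2, 0 °C
Reagents that add atoms: iodine, II
Why: Hydrozirconation is a syn addition, the excess of Cp2Zr(H)Cl at 50 °C equilibrates zirconium to the less hindered methyl-bearing alkyne carbon, and iodinolysis with retention should give the E-iodide (future C10=C1), a minor regioisomer being removable by chromatography.

Step 3
Reactants: 5 ethyl (3S)-4-chloro-3-hydroxybutanoate
Product: 6 ethyl 2-[(2S)-oxiran-2-yl]acetate
Conditions: Ag2O, DME, 60 °C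
Reagents that add atoms: none
Why: Silver-assisted intramolecular Williamson closure of the chlorohydrin forms the terminal epoxide without an alkoxide base that would eliminate to the 4-hydroxybut-2-enoate, and the carbinol centre (future C8) is not touched.

Step 4
Reactants: 4 E-alkenyl iodide; 6 ethyl 2-[(2S)-oxiran-2-yl]acetate
Product: 9 ethyl (3R,5E)-3-hydroxy-8-[(4-methoxyphenyl)methoxy]-5-methyloct-5-enoate, via alkenyllithium 7 (not isolated), via alkenylmagnesium bromide 8 (not isolated)
Conditions: t-BuLi (2 equiv), Et2O, −78 °C; MgBr2·OEt2; then 6, CuBr·SMe2 (10 mol %), THF, −40 °C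
Reagents that add atoms: none
Why: Iodine–lithium exchange and transmetalation keep the alkene geometry, and the copper-catalysed Grignard opening of the terminal epoxide is an SN2 attack at the primary carbon (C9–C10 bond) that leaves the C8 stereocentre as it was in 6.

Step 5
Reactants: 9 β-hydroxy ester; 10 tert-butyl bromoacetate
Product: 12 4-tert-butyl 1-ethyl (2R)-2-[(1R,3E)-1-hydroxy-6-[(4-methoxyphenyl)methoxy]-3-methylhex-3-en-1-yl]butanedioate, via dilithium alkoxide enolate 11 (not isolated)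
Conditions: LiN(i-Pr)2 (2.2 equiv), THF, −78 → −20 °C; then 10, DMPU, −78 → −20 °C
Reagents that add atoms: none
Why: In this Fráter–Seebach alkylation the lithium-chelated dianion of the β-hydroxy ester is alkylated on the face opposite the C9 chain, which should place the acetate arm anti to the C8 hydroxyl and so set C7.

Step 6
Reactants: 12 succinate diester
Product: 13 tert-butyl (3R,4R,6E)-4-hydroxy-3-[methoxy(methyl)carbamoyl]-9-[(4-methoxyphenyl)methoxy]-6-methylnon-6-enoate
Conditions: MeNH(OMe)·HCl (3 equiv), i-PrMgCl (7 equiv), THF, −20 → 0 °C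
Reagents that add atoms: N,O-dimethylhydroxylamine hydrochloride, CNOC.Cl
Why: Aminolysis of the ethyl ester by the chloromagnesium amide of N,O-dimethylhydroxylamine gives the Weinreb amide, the bulky tert-butyl ester being inert and the low temperature protecting C7 from epimerisation.

Step 7
Reactants: 13 Weinreb amide; 14 tert-butyldimethyl(prop-2-yn-1-yloxy)silane
Product: 16 tert-butyl (3R,4R,6E)-3-(4-{[tert-butyl(dimethyl)silyl]oxy}but-2-ynoyl)-4-hydroxy-9-[(4-methoxyphenyl)methoxy]-6-methylnon-6-enoate, via lithium acetylide 15 (not isolated)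
Conditions: 14, n-BuLi, THF, −78 °C; then 13, −78 → −20 °C
Reagents that add atoms: none
Why: Weinreb ketone synthesis: the lithium acetylide adds once because the chelated tetrahedral adduct survives until work-up, so the ynone that carries C4, C5, C6 and C15 is formed without touching C7 or C8.

Step 8
Reactants: 16 β-hydroxy ynone
Product: 17 tert-butyl (3R,4R,6E)-3-[(2Z)-4-{[tert-butyl(dimethyl)silyl]oxy}-3-iodobut-2-enoyl]-4-hydroxy-9-[(4-methoxyphenyl)methoxy]-6-methylnon-6-enoate
Conditions: NaI, AcOH, 23 °C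
Reagents that add atoms: sodium iodide, [Na+].[I-]
Why: Conjugate hydroiodination of the ynone is a kinetically controlled anti addition of H and I, so iodine should end on C4 cis to the C6 carbonyl (Z), which fixes the 4Z geometry of the later ring alkene.

Step 9
Reactants: 17 β-hydroxy Z-iodoenone; 18 3-methylbutanal
Product: 19 tert-butyl (3S,4R,6E)-3-[(1S,2Z)-4-{[tert-butyl(dimethyl)silyl]oxy}-1-hydroxy-3-iodobut-2-en-1-yl]-9-[(4-methoxyphenyl)methoxy]-6-methyl-4-[(3-methylbutanoyl)oxy]non-6-enoate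
Conditions: SmI2 (0.3 equiv), 18 (6 equiv), THF, −10 °C
Reagents that add atoms: none
Why: In this Evans–Tishchenko reduction the samarium-bound hemiacetal formed from the C8 hydroxyl and 18 passes hydride to the C6 ketone through a chair-like six-membered transition state, which should give the 1,3-anti C6 alcohol and leave the isovalerate on the C8 oxygen in the same event.

Step 10
Reactants: 19 γ-hydroxy tert-butyl ester
Product: 20 (4R,5S)-5-[(1Z)-3-{[tert-butyl(dimethyl)silyl]oxy}-2-iodoprop-1-en-1-yl]-4-[(1R,3E)-6-[(4-methoxyphenyl)methoxy]-3-methyl-1-[(3-methylbutanoyl)oxy]hex-3-en-1-yl]oxolan-2-one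
Conditions: CSA (0.1 equiv), PhMe, 40 °C
Reagents that add atoms: none
Why: Acid-catalysed lactonisation (intramolecular transesterification, 5-exo-trig) of the γ-hydroxy tert-butyl ester closes the lactone onto the free C6 oxygen with loss of tert-butanol, the C8 oxygen being blocked as its ester, and creates no new stereocentre.

Step 11
Reactants: 20 trans-lactone
Product: 24 (4R,5S)-5-[(1Z)-3-{[tert-butyl(dimethyl)silyl]oxy}-2-iodoprop-1-en-1-yl]-4-[(1R,3E)-6-[(4-methoxyphenyl)methoxy]-3-methyl-1-[(3-methylbutanoyl)oxy]hex-3-en-1-yl]-3-methylideneoxolan-2-one, via lithium enolate 21 (not isolated), via Mannich base 22 (not isolated), via trimethylammonium iodide 23 (not isolated)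
Conditions: LiN(SiMe3)2 (1.05 equiv), THF, −78 °C; CH2=NMe2+ I−, −78 → 0 °C; MeI, CH2Cl2, 23 °C; aq. NaHCO3
Reagents that add atoms: Eschenmoser's salt (N,N-dimethylmethyleneiminium iodide), C=[N+](C)C.[I-]
Why: Mannich-type α-methylenation: LiN(SiMe3)2 should enolise only the lactone, which is several pKa units more acidic than the open-chain isovalerate, the enolate is trapped at −78 °C by the iminium salt, and quaternisation followed by bicarbonate-induced elimination gives the exocyclic alkene (C13).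

Step 12
Reactants: 24 α-methylene lactone PMB ether
Product: 25 (4R,5S)-5-[(1Z)-3-{[tert-butyl(dimethyl)silyl]oxy}-2-iodoprop-1-en-1-yl]-4-[(1R,3E)-6-hydroxy-3-methyl-1-[(3-methylbutanoyl)oxy]hex-3-en-1-yl]-3-methylideneoxolan-2-one
Conditions: DDQ, CH2Cl2/pH 7 buffer, 0 °C
Reagents that add atoms: none
Why: Oxidative cleavage of the PMB ether by DDQ (benzylic hydride abstraction and hydrolysis) frees the C3 alcohol while the silyl ether, both esters, the alkenyl iodide and the methylene lactone stay intact.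

Step 13
Reactants: 25 primary alcohol
Product: 26 (4R,5S)-5-[(1Z)-3-{[tert-butyl(dimethyl)silyl]oxy}-2-iodoprop-1-en-1-yl]-4-[(1R,3E)-3-methyl-1-[(3-methylbutanoyl)oxy]-6-oxohex-3-en-1-yl]-3-methylideneoxolan-2-one
Conditions: DMP, NaHCO3, CH2Cl2, 0 °C
Reagents that add atoms: none
Why: Buffered Dess–Martin oxidation gives the β,γ-unsaturated C3 aldehyde under non-basic conditions, and the aldehyde is used at once so that the C1=C10 alkene cannot move into conjugation.

Step 14
Reactants: 26 iodo aldehyde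
Product: 28 (1(10)E,4Z,6R,7R,8R)-15-{[tert-butyl(dimethyl)silyl]oxy}-3-hydroxy-8-[(3-methylbutanoyl)oxy]germacra-1(10),4,11(13)-trien-12,6-olide as both C3 epimers, via alkenylchromium dichloride 27 (not isolated)
Conditions: CrCl2 (10 equiv), NiCl2 (2 mol %), DMSO/THF (1:3), 23 °C, syringe-pump addition to 2 mM
Reagents that add atoms: none
Why: Intramolecular Nozaki–Hiyama–Kishi coupling: nickel-catalysed activation of the C4–I bond and transmetalation to chromium give an alkenylchromium species that adds only to the aldehyde, with retention of the Z geometry, to close the C3–C4 bond of the ten-membered ring, and both C3 epimers converge in step 15.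

Step 15
Reactants: 28 macrocyclic allylic alcohol
Product: 29 (1(10)E,4Z,6R,7R,8R)-15-{[tert-butyl(dimethyl)silyl]oxy}-8-[(3-methylbutanoyl)oxy]-3-oxogermacra-1(10),4,11(13)-trien-12,6-olide
Conditions: DMP, NaHCO3, CH2Cl2, 0 °C
Reagents that add atoms: none
Why: Dess–Martin oxidation of the allylic C3 alcohol gives the 4Z-enone under buffered, non-basic conditions that should leave the skipped C1=C10 alkene in place.

Step 16
Reactants: 29 dienone
Product: 30 (1R,4Z,6R,7R,8R,10R)-15-{[tert-butyl(dimethyl)silyl]oxy}-1,10-epoxy-8-[(3-methylbutanoyl)oxy]-3-oxogermacra-4,11(13)-dien-12,6-olide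
Conditions: mCPBA, NaHCO3, CH2Cl2, −20 → 0 °C
Reagents that add atoms: 3-chloroperoxybenzoic acid, O=C(OO)c1cccc(Cl)c1
Why: Prilezhaev epoxidation attacks only the electron-rich C1=C10 alkene (the enone and the methylene lactone are deactivated), and the peracid should approach the outer face of this E-alkene in the preferred ring conformer, as in natural 1β,10α-epoxygermacranolides, to give the (1R,10R)-epoxide.

Step 17
Reactants: 30 3-oxo 1(10)-epoxide
Product: 31 (1R,4Z,6R,7R,8R,10S)-15-{[tert-butyl(dimethyl)silyl]oxy}-3,10-epoxy-1-hydroxy-8-[(3-methylbutanoyl)oxy]germacra-2,4,11(13)-trien-12,6-olide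
Conditions: CSA (0.2 equiv), 4 Å MS, CH2Cl2, −20 → 0 °C; then Et3N
Reagents that add atoms: none
Why: Protonation of the epoxide weakens the bond from oxygen to tertiary C10, the C3 carbonyl oxygen (1,4 to C10 and on the inner face of the ring) adds to C10 anti to the leaving oxygen, and the bridged oxocarbenium ion then loses a C2 proton to give the dienol ether with the former epoxide oxygen as the C1 hydroxyl. The closest known reaction type is the acid-catalysed cyclisation of β,γ-epoxy ketones to 3-hydroxy-2,3-dihydrofurans (the first stage of the epoxy-ketone furan synthesis), here run across a ten-membered ring as in transannular openings of germacranolide 1(10)-epoxides. The five-membered ring O–C3–C2–C1–C10 closes in a 5-endo epoxide-opening mode, which is tolerated because C10 is tertiary and reacts with carbocation-like character. C10 is set by inversion and is therefore controlled by the (1R,10R)-epoxide configuration, while C1 keeps its configuration and is oxidised later. The step needs attack at C10 and not C1, secured by the tertiary centre and the impossibility of a four-membered ring, and capture by the ketone oxygen in preference to the C8 ester carbonyl or a 1,2-hydride shift, secured by the proximity of C3=O, a weak Brønsted acid and low temperature; aromatisation to a furan is blocked because C10 is quaternary.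

Step 18
Reactants: 31 bridged dihydrofuranol
Product: 32 (4Z,6R,7R,8R,10S)-15-{[tert-butyl(dimethyl)silyl]oxy}-3,10-epoxy-8-[(3-methylbutanoyl)oxy]-1-oxogermacra-2,4,11(13)-trien-12,6-olide
Conditions: MnO2, CH2Cl2, 23 °C
Reagents that add atoms: none
Why: Allylic oxidation with MnO2 converts the C1 alcohol next to the enol ether into the carbonyl of the 3(2H)-furanone under neutral conditions that spare the acid-labile dienol ether.

Step 19
Reactants: 32 silyl-protected furanone
Product: 33 (4Z,6R,7R,8R,10S)-3,10-epoxy-15-hydroxy-8-[(3-methylbutanoyl)oxy]-1-oxogermacra-2,4,11(13)-trien-12,6-olide (CNP0171896.1)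
Conditions: HF·pyridine, pyridine/THF, 0 °C
Reagents that add atoms: none
Why: Fluoride-mediated desilylation with buffered HF·pyridine frees the C15 alcohol without base, so the methylene lactone, the furanone and the isovalerate are kept and the target is obtained.

Compound list
1 | pent-3-yn-1-ol | CC#CCCO | starting material
2 | 1-methoxy-4-[(pent-3-yn-1-yloxy)methyl]benzene | CC#CCCOCc1ccc(OC)cc1 | intermediate
3 | alkenylzirconocene chloride from 2 (zirconium on the methyl-bearing carbon, trans to the chain) | C/C(=C\CCOCc1ccc(OC)cc1)[Zr](Cl)(C1C=CC=C1)C1C=CC=C1 | intermediate (not isolated)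
4 | 1-({[(3E)-4-iodopent-3-en-1-yl]oxy}methyl)-4-methoxybenzene | C/C(I)=C\CCOCc1ccc(OC)cc1 | intermediate
5 | ethyl (3S)-4-chloro-3-hydroxybutanoate | CCOC(=O)C[C@H](O)CCl | starting material
6 | ethyl 2-[(2S)-oxiran-2-yl]acetate | CCOC(=O)C[C@H]1CO1 | intermediate
7 | alkenyllithium from 4 (lithium in place of iodine, geometry retained) | C/C([Li])=C\CCOCc1ccc(OC)cc1 | intermediate (not isolated)
8 | alkenylmagnesium bromide from 7 | C/C([Mg]Br)=C\CCOCc1ccc(OC)cc1 | intermediate (not isolated)
9 | ethyl (3R,5E)-3-hydroxy-8-[(4-methoxyphenyl)methoxy]-5-methyloct-5-enoate | CCOC(=O)C[C@H](O)C/C(C)=C/CCOCc1ccc(OC)cc1 | intermediate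
10 | tert-butyl bromoacetate | CC(C)(C)OC(=O)CBr | starting material
11 | dilithium alkoxide ester enolate of 9 | CCOC(O[Li])=C[C@H](O[Li])C/C(C)=C/CCOCc1ccc(OC)cc1 | intermediate (not isolated)
12 | 4-tert-butyl 1-ethyl (2R)-2-[(1R,3E)-1-hydroxy-6-[(4-methoxyphenyl)methoxy]-3-methylhex-3-en-1-yl]butanedioate | CCOC(=O)[C@H](CC(=O)OC(C)(C)C)[C@H](O)C/C(C)=C/CCOCc1ccc(OC)cc1 | intermediate
13 | tert-butyl (3R,4R,6E)-4-hydroxy-3-[methoxy(methyl)carbamoyl]-9-[(4-methoxyphenyl)methoxy]-6-methylnon-6-enoate | CON(C)C(=O)[C@H](CC(=O)OC(C)(C)C)[C@H](O)C/C(C)=C/CCOCc1ccc(OC)cc1 | intermediate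
14 | tert-butyldimethyl(prop-2-yn-1-yloxy)silane | C#CCO[Si](C)(C)C(C)(C)C | starting material
15 | lithium acetylide of 14 | [Li]C#CCO[Si](C)(C)C(C)(C)C | intermediate (not isolated)
16 | tert-butyl (3R,4R,6E)-3-(4-{[tert-butyl(dimethyl)silyl]oxy}but-2-ynoyl)-4-hydroxy-9-[(4-methoxyphenyl)methoxy]-6-methylnon-6-enoate | CC(C)(C)[Si](C)(C)OCC#CC(=O)[C@H](CC(=O)OC(C)(C)C)[C@H](O)C/C(C)=C/CCOCc1ccc(OC)cc1 | intermediate
17 | tert-butyl (3R,4R,6E)-3-[(2Z)-4-{[tert-butyl(dimethyl)silyl]oxy}-3-iodobut-2-enoyl]-4-hydroxy-9-[(4-methoxyphenyl)methoxy]-6-methylnon-6-enoate | CC(C)(C)[Si](C)(C)OC/C(I)=C/C(=O)[C@H](CC(=O)OC(C)(C)C)[C@H](O)C/C(C)=C/CCOCc1ccc(OC)cc1 | intermediate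
18 | 3-methylbutanal | CC(C)CC=O | starting material
19 | tert-butyl (3S,4R,6E)-3-[(1S,2Z)-4-{[tert-butyl(dimethyl)silyl]oxy}-1-hydroxy-3-iodobut-2-en-1-yl]-9-[(4-methoxyphenyl)methoxy]-6-methyl-4-[(3-methylbutanoyl)oxy]non-6-enoate | CC(C)(C)[Si](C)(C)OC/C(I)=C/[C@@H](O)[C@H](CC(=O)OC(C)(C)C)[C@H](OC(=O)CC(C)C)C/C(C)=C/CCOCc1ccc(OC)cc1 | intermediate
20 | (4R,5S)-5-[(1Z)-3-{[tert-butyl(dimethyl)silyl]oxy}-2-iodoprop-1-en-1-yl]-4-[(1R,3E)-6-[(4-methoxyphenyl)methoxy]-3-methyl-1-[(3-methylbutanoyl)oxy]hex-3-en-1-yl]oxolan-2-one | O=C1O[C@H](/C=C(\I)CO[Si](C)(C)C(C)(C)C)[C@H](C1)[C@H](OC(=O)CC(C)C)C/C(C)=C/CCOCc1ccc(OC)cc1 | intermediate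
21 | lithium enolate of lactone 20 | [Li]OC1=C[C@@H]([C@H](O1)/C=C(\I)CO[Si](C)(C)C(C)(C)C)[C@H](OC(=O)CC(C)C)C/C(C)=C/CCOCc1ccc(OC)cc1 | intermediate (not isolated)
22 | Mannich base, the 3-[(dimethylamino)methyl] derivative of 20 (C11 epimers) | CN(C)CC1C(=O)O[C@H](/C=C(\I)CO[Si](C)(C)C(C)(C)C)[C@H]1[C@H](OC(=O)CC(C)C)C/C(C)=C/CCOCc1ccc(OC)cc1 | intermediate (not isolated)
23 | trimethylammonium iodide of 22 | C[N+](C)(C)CC1C(=O)O[C@H](/C=C(\I)CO[Si](C)(C)C(C)(C)C)[C@H]1[C@H](OC(=O)CC(C)C)C/C(C)=C/CCOCc1ccc(OC)cc1.[I-] | intermediate (not isolated)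
24 | (4R,5S)-5-[(1Z)-3-{[tert-butyl(dimethyl)silyl]oxy}-2-iodoprop-1-en-1-yl]-4-[(1R,3E)-6-[(4-methoxyphenyl)methoxy]-3-methyl-1-[(3-methylbutanoyl)oxy]hex-3-en-1-yl]-3-methylideneoxolan-2-one | C=C1C(=O)O[C@H](/C=C(\I)CO[Si](C)(C)C(C)(C)C)[C@H]1[C@H](OC(=O)CC(C)C)C/C(C)=C/CCOCc1ccc(OC)cc1 | intermediate
25 | (4R,5S)-5-[(1Z)-3-{[tert-butyl(dimethyl)silyl]oxy}-2-iodoprop-1-en-1-yl]-4-[(1R,3E)-6-hydroxy-3-methyl-1-[(3-methylbutanoyl)oxy]hex-3-en-1-yl]-3-methylideneoxolan-2-one | C=C1C(=O)O[C@H](/C=C(\I)CO[Si](C)(C)C(C)(C)C)[C@H]1[C@H](OC(=O)CC(C)C)C/C(C)=C/CCO | intermediate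
26 | (4R,5S)-5-[(1Z)-3-{[tert-butyl(dimethyl)silyl]oxy}-2-iodoprop-1-en-1-yl]-4-[(1R,3E)-3-methyl-1-[(3-methylbutanoyl)oxy]-6-oxohex-3-en-1-yl]-3-methylideneoxolan-2-one | C=C1C(=O)O[C@H](/C=C(\I)CO[Si](C)(C)C(C)(C)C)[C@H]1[C@H](OC(=O)CC(C)C)C/C(C)=C/CC=O | intermediate
27 | alkenylchromium dichloride from 26 (chromium in place of iodine) | C=C1C(=O)O[C@H](/C=C(\[Cr](Cl)Cl)CO[Si](C)(C)C(C)(C)C)[C@H]1[C@H](OC(=O)CC(C)C)C/C(C)=C/CC=O | intermediate (not isolated)
28 | (1(10)E,4Z,6R,7R,8R)-15-{[tert-butyl(dimethyl)silyl]oxy}-3-hydroxy-8-[(3-methylbutanoyl)oxy]germacra-1(10),4,11(13)-trien-12,6-olide, both C3 epimers | C=C1C(=O)O[C@@H]2/C=C(/CO[Si](C)(C)C(C)(C)C)C(O)C/C=C(C)/C[C@@H](OC(=O)CC(C)C)[C@@H]12 | intermediate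
29 | (1(10)E,4Z,6R,7R,8R)-15-{[tert-butyl(dimethyl)silyl]oxy}-8-[(3-methylbutanoyl)oxy]-3-oxogermacra-1(10),4,11(13)-trien-12,6-olide | C=C1C(=O)O[C@@H]2/C=C(/CO[Si](C)(C)C(C)(C)C)C(=O)C/C=C(C)/C[C@@H](OC(=O)CC(C)C)[C@@H]12 | intermediate
30 | (1R,4Z,6R,7R,8R,10R)-15-{[tert-butyl(dimethyl)silyl]oxy}-1,10-epoxy-8-[(3-methylbutanoyl)oxy]-3-oxogermacra-4,11(13)-dien-12,6-olide | C=C1C(=O)O[C@@H]2/C=C(/CO[Si](C)(C)C(C)(C)C)C(=O)C[C@H]3O[C@]3(C)C[C@@H](OC(=O)CC(C)C)[C@@H]12 | intermediate (key-step precursor)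
31 | (1R,4Z,6R,7R,8R,10S)-15-{[tert-butyl(dimethyl)silyl]oxy}-3,10-epoxy-1-hydroxy-8-[(3-methylbutanoyl)oxy]germacra-2,4,11(13)-trien-12,6-olide | C=C1C(=O)O[C@@H]2/C=C(/CO[Si](C)(C)C(C)(C)C)C3=C[C@@H](O)[C@](C)(C[C@@H](OC(=O)CC(C)C)[C@@H]12)O3 | intermediate (key-step product)
32 | (4Z,6R,7R,8R,10S)-15-{[tert-butyl(dimethyl)silyl]oxy}-3,10-epoxy-8-[(3-methylbutanoyl)oxy]-1-oxogermacra-2,4,11(13)-trien-12,6-olide | C=C1C(=O)O[C@@H]2/C=C(/CO[Si](C)(C)C(C)(C)C)C3=CC(=O)[C@](C)(C[C@@H](OC(=O)CC(C)C)[C@@H]12)O3 | intermediate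
33 | (4Z,6R,7R,8R,10S)-3,10-epoxy-15-hydroxy-8-[(3-methylbutanoyl)oxy]-1-oxogermacra-2,4,11(13)-trien-12,6-olide (CNP0171896.1) | C=C1C(=O)O[C@@H]2/C=C(/CO)C3=CC(=O)[C@](C)(C[C@@H](OC(=O)CC(C)C)[C@@H]12)O3 | target

Total step count: 19.
Longest linear sequence: 18 steps (from 1 through steps 1, 2 and 4–19); step 3 is a one-step side branch.

The three steps most likely to fail

1. Step 17 (key step). The C10 cation may be diverted in three ways: participation of the C8 ester carbonyl (six-membered acyloxonium ion, then acyl shift), a 1,2-hydride shift to a C1 ketone, or hydration of the bridged oxocarbenium ion to a hemiketal that does not dehydrate. Over-exposure to acid may also ionise the allylic C1 hydroxyl of the dienol ether. The fallback sets out from 28 and comes back at 32. The C3 alcohols 28 are epoxidised with mCPBA at C1=C10 to give, from the 3S epimer, the 3-hydroxy 1,10-epoxide F1. Under catalytic CSA its C3 hydroxyl opens the epoxide at C10 (transannular etherification of an epoxy alcohol) to give the saturated 3,10-ether 1-alcohol F2. Dess–Martin oxidation gives the 1-ketone F3, and IBX-mediated α,β-dehydrogenation across C2–C3 (DMSO, 70 °C) gives 32.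

2. Step 14. Oligomerisation may outrun closure of the strained ten-membered ring, the alkenyl iodide may be reduced to the alkene, or the C1=C10 alkene of the aldehyde may move into conjugation before coupling. The fallback sets out from 26 and comes back at 29, so that step 15 is no longer needed. Pinnick oxidation (NaClO2, NaH2PO4, 2-methylbut-2-ene) gives the carboxylic acid F4. Exchange of iodide for tin (Me3SnSnMe3, Pd(PPh3)4) gives the alkenylstannane acid F5. 1-Chloro-N,N,2-trimethylprop-1-en-1-amine gives the acid chloride F6, and an intramolecular Stille acylation under high dilution (Pd2(dba)3, tri(2-furyl)phosphine, PhMe) closes the C3–C4 bond directly as the ketone 29.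

3. Step 16. Oxygen may be delivered to the wrong face of C1=C10 if the ring conformation does not shield the inner face, and the wrong epoxide would lead to the wrong C10 configuration after inversion. The m-chlorobenzoic acid formed may also trigger early cyclisation or elimination. The fallback sets out from 29 and comes back at 30. It replaces substrate control by catalyst control: Shi epoxidation with the D-fructose-derived ketone and KHSO5 (Oxone) in buffered MeCN/dimethoxymethane at 0 °C should give the (1R,10R)-epoxide whatever the ring conformation. It makes no new compound (F0).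

Further compounds
F1 | step 17 | (1R,3S,4Z,6R,7R,8R,10R)-15-{[tert-butyl(dimethyl)silyl]oxy}-1,10-epoxy-3-hydroxy-8-[(3-methylbutanoyl)oxy]germacra-4,11(13)-dien-12,6-olide | C=C1C(=O)O[C@@H]2/C=C(/CO[Si](C)(C)C(C)(C)C)[C@@H](O)C[C@H]3O[C@]3(C)C[C@@H](OC(=O)CC(C)C)[C@@H]12
F2 | step 17 | (1R,3S,4Z,6R,7R,8R,10S)-15-{[tert-butyl(dimethyl)silyl]oxy}-3,10-epoxy-1-hydroxy-8-[(3-methylbutanoyl)oxy]germacra-4,11(13)-dien-12,6-olide | C=C1C(=O)O[C@@H]2/C=C(/CO[Si](C)(C)C(C)(C)C)[C@@H]3C[C@@H](O)[C@](C)(C[C@@H](OC(=O)CC(C)C)[C@@H]12)O3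
F3 | step 17 | (3S,4Z,6R,7R,8R,10S)-15-{[tert-butyl(dimethyl)silyl]oxy}-3,10-epoxy-8-[(3-methylbutanoyl)oxy]-1-oxogermacra-4,11(13)-dien-12,6-olide | C=C1C(=O)O[C@@H]2/C=C(/CO[Si](C)(C)C(C)(C)C)[C@@H]3CC(=O)[C@](C)(C[C@@H](OC(=O)CC(C)C)[C@@H]12)O3
F4 | step 14 | (3E,6R)-6-[(2S,3R)-2-[(1Z)-3-{[tert-butyl(dimethyl)silyl]oxy}-2-iodoprop-1-en-1-yl]-4-methylidene-5-oxooxolan-3-yl]-4-methyl-6-[(3-methylbutanoyl)oxy]hex-3-enoic acid | C=C1C(=O)O[C@H](/C=C(\I)CO[Si](C)(C)C(C)(C)C)[C@H]1[C@H](OC(=O)CC(C)C)C/C(C)=C/CC(=O)O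
F5 | step 14 | (3E,6R)-6-[(2S,3R)-2-[(1Z)-3-{[tert-butyl(dimethyl)silyl]oxy}-2-(trimethylstannyl)prop-1-en-1-yl]-4-methylidene-5-oxooxolan-3-yl]-4-methyl-6-[(3-methylbutanoyl)oxy]hex-3-enoic acid | C=C1C(=O)O[C@H](/C=C(\[Sn](C)(C)C)CO[Si](C)(C)C(C)(C)C)[C@H]1[C@H](OC(=O)CC(C)C)C/C(C)=C/CC(=O)O
F6 | step 14 | acid chloride of F5 | C=C1C(=O)O[C@H](/C=C(\[Sn](C)(C)C)CO[Si](C)(C)C(C)(C)C)[C@H]1[C@H](OC(=O)CC(C)C)C/C(C)=C/CC(=O)Cl
F0 | step 16 | none | none
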